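How much product stands in this flask at the end of the run, and which change adds most?

    free catalyst → spent catalyst A (k1 = 0.14 s⁻¹)
    coupling partner + second catalyst + intermediate → second catalyst + product (k2 = 650 M⁻² s⁻¹)
    solid reagent ⇌ coupling partner, rate k3*(cs3 - [coupling partner]) while solid is left; crystals form when [coupling partner] > cs3 (cs3 = 18 mM, k3 = 0.32 s⁻¹)
    free catalyst + impurity → spent catalyst B (k4 = 48000 M⁻¹ s⁻¹)
    substrate + free catalyst → free catalyst + intermediate (k5 = 13000 M⁻¹ s⁻¹)

substrate 0.020 M; solid reagent 0.0220 M; free catalyst 11 µM; second catalyst 2.0 mM; impurity 11 µM; time 10 s

- solid reagent is a solid; its amount is given per volume of the solution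
- at the start none of the solid reagent is in solution
- run time (flask): 10 s

- how much product there is at 10 s, in percent of the substrate charged
- the change that raises the amount of product at 10 s, in percent of the substrate charged most ("none" if none brings more than 2 percentage points) (north / west / north-west / none)
- amount of product at 10 s, in percent of the substrate charged, after north-west

- north: doubling the amount of free catalyst, all else as stated
- west: doubling the dissolution coefficient of step 3, all else as stated
- north-west: doubling the solubility in step 3, all else as stated

Product needs intermediate, and intermediate needs free catalyst. Substrate and impurity both meet that same free catalyst, so however [free catalyst] falls, their logarithmic losses keep one ratio, the selectivity factor S: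

ln([substrate] charged / [substrate] left) = S × ln([impurity] charged / [impurity] left)

S = 13000 M⁻¹ s⁻¹ / 48000 M⁻¹ s⁻¹ = 0.271

You can solve two extreme flasks in your head. If impurity stayed at its charge, catalyst would die at a steady 0.668 s⁻¹ and substrate would end at 80.7%. With no impurity, catalyst would die at 0.14 s⁻¹ and substrate would stand at 46.3% at 10 s.

The real flask starts near the first extreme, since impurity kills faster than the first-order decay. But each kill removes an impurity, so that rate drifts down. My reckoning takes impurity at half its charge on average:

share of catalyst killed by impurity = 65.3%

Catalyst and impurity are charged equally, so about 34.7% of the impurity survives, and S leaves substrate at 75.0%. Coupling runs at 0.0234 s⁻¹ at saturation, and the partner lags by 3.12 s, so I expect somewhat under 4.01% product. I back north, because doubled catalyst outnumbers the impurity.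

The forecast says 3.4% (3% to 3.9%), north, and 4.9% (4.3% to 5.5%) after north-west; its first number is lower than my figure. Its grounds begin with this: “The impurity and first-order decay kill the catalyst within a few seconds”.

The simulation gives 3.45%, north with a gain of 3.7 percentage points (west 0.56 points, north-west 1.4 points), and 4.89% after north-west.

In this flask the half-life of substrate by the catalyst's step stretches from 4.8 s at the charge to 14 s at 2.11 s and 3.4 min at 10.0 s, far longer than the run. Meanwhile half of the coupling's turnover comes only by 6.50 s, against 1.46 s for the making of intermediate. With 32% of the impurity left, S gives 73.7% substrate, and the flask shows 74%.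

In the neighbour flask with 4.4 × 10⁻⁵ M of free catalyst, 0.018% of the impurity is left at 10 s, so S gives 9.70% substrate. The computed flask holds 9.7% substrate and 11.6% product.

The constants used here stand for no real mixture, and the outcome is calculated.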